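**Retrosynthetic overview**
1. Rings A, B and C, with C2 and C3, are bought as (+)-dihydrorobinetin (1); reducing its C4 ketone gives (+)-leucorobinetinidin (2), whose 4-OH is the leaving group.
2. Rings D, E and F, with both of their stereocentres, are bought as (−)-epigallocatechin (3).
3. Key disconnection: the interflavanyl bond from C4 (ring C) to C6 (ring D). Acid ionises 2 to the benzylic cation (4), which 3 captures anti to the C3 hydroxyl to give the target (5).
4. Ring order: no ring is built; the two bought tricyclic units are joined last, without protecting groups.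

Assumption: 1 and 3 are bought as the natural enantiomers named; because the route has only two steps, the closing risk ranking names step 2 twice (two independent failure modes) and then step 1.

**Route**

Step 1
Reactants: 1 (+)-dihydrorobinetin
Product: 2 (+)-leucorobinetinidin [(2R,3S,4R)-2,3-trans-3,4-trans-flavan-3,4,7,3',4',5'-hexol]
Conditions: NaBH4 (5 equiv), EtOH, N2, 0 °C → rt, 6 h; AcOH/H2O to pH 5, EtOAc extraction
Reagents that add atoms: none
Why: Borohydride carbonyl reduction: with the 2-aryl and 3-hydroxyl groups equatorial on the half-chair of ring C, hydride enters axially on the face of the C3 hydroxyl, so the new 4-OH is equatorial and trans to 3-OH (4R) while C2 and C3 are untouched; any 4-epimer would ionise to the same cation in step 2.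

Step 2
Reactants: 2 (+)-leucorobinetinidin; 3 (−)-epigallocatechin (4 equiv, excess recovered)
Product: 5 robinetinidol-(4α→6)-epigallocatechin (target), via flavan-4-yl cation 4 (not isolated)
Conditions: 0.1 M aq. HCl (degassed), N2, rt, 16 h; EtOAc extraction; Sephadex LH-20 (EtOH), then C18 preparative HPLC
Reagents that add atoms: none
Why: Acid-catalysed SN1 Friedel–Crafts alkylation: loss of water gives the benzylic cation stabilised by the 7-OH (an O-protonated para-quinone methide), the phloroglucinol-type ring D of 3 captures it, and attack anti to the C3 hydroxyl of the 2,3-trans half-chair sets C4 as 3,4-trans (4α, 4S) under control of the bought C3 centre; C6 versus C8 of ring D is not controlled, so the C6-linked isomer 5 is separated from the C8-linked regioisomer.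

**Compound list**
1 | (+)-dihydrorobinetin, (2R,3R)-3,7-dihydroxy-2-(3,4,5-trihydroxyphenyl)-2,3-dihydro-4H-chromen-4-one (2,3-trans) | Oc1ccc2c(c1)O[C@H](c1cc(O)c(O)c(O)c1)[C@@H](O)C2=O | starting material
2 | (+)-leucorobinetinidin, (2R,3S,4R)-2-(3,4,5-trihydroxyphenyl)-3,4-dihydro-2H-chromene-3,4,7-triol (2,3-trans-3,4-trans) | Oc1ccc2c(c1)O[C@H](c1cc(O)c(O)c(O)c1)[C@@H](O)[C@@H]2O | intermediate
3 | (−)-epigallocatechin, (2R,3R)-2-(3,4,5-trihydroxyphenyl)-3,4-dihydro-2H-chromene-3,5,7-triol (2,3-cis) | Oc1cc2c(c(O)c1)C[C@@H](O)[C@@H](c1cc(O)c(O)c(O)c1)O2 | starting material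
4 | flavan-4-yl cation, (2R,3S)-3,7-dihydroxy-2-(3,4,5-trihydroxyphenyl)chroman-4-ylium | Oc1ccc2c(c1)O[C@H](c1cc(O)c(O)c(O)c1)[C@@H](O)[CH+]2 | intermediate
5 | robinetinidol-(4α→6)-epigallocatechin, (2R,3S,4S)-2-(3,4,5-trihydroxyphenyl)-4-[(2R,3R)-3,5,7-trihydroxy-2-(3,4,5-trihydroxyphenyl)-3,4-dihydro-2H-chromen-6-yl]-3,4-dihydro-2H-chromene-3,7-diol | Oc1ccc2c(c1)O[C@H](c1cc(O)c(O)c(O)c1)[C@@H](O)[C@@H]2c1c(O)cc2c(c1O)C[C@@H](O)[C@@H](c1cc(O)c(O)c(O)c1)O2 | target

**Totals**
Total step count: 2. Longest linear sequence: 2.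

**Steps most likely to fail, with fallbacks**

Step 2, regiochemistry. C8 of ring D is normally the more nucleophilic position, so 5 is expected to be a minor part of the dimer fraction (roughly a tenth to a seventh, an estimate from analogous 5-deoxy couplings). It has to be separated from the 4→8 isomers.
Fallback, setting out from 1 and 3 and coming back at 5: block C8 with bromine and couple benzyl ethers under Lewis acid.
- 1 is benzylated on its four phenols (BnBr, K2CO3, DMF, N2) to 7,3',4',5'-tetra-O-benzyldihydrorobinetin F1.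
- F1 is reduced (NaBH4, THF/EtOH) to 7,3',4',5'-tetra-O-benzylleucorobinetinidin F2.
- 3 is benzylated in the same way to 5,7,3',4',5'-penta-O-benzylepigallocatechin F3.
- F3 is brominated at C8 (NBS, CH2Cl2, −20 °C) to 8-bromo-5,7,3',4',5'-penta-O-benzylepigallocatechin F4.
- BF3·OEt2 (CH2Cl2, −30 → 0 °C) joins F2 to F4 (3 equiv), whose only free position on ring D is C6. This gives 7,3',4',5'-tetra-O-benzylrobinetinidol-(4α→6)-8-bromo-5,7,3',4',5'-penta-O-benzylepigallocatechin F5.
- H2, Pd(OH)2 on carbon and Et3N in THF/MeOH/H2O remove the nine benzyl groups and the bromine to give 5.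

Step 2, configuration at C4 and over-condensation. A 5-deoxy cation is less face-selective than a phloroglucinol-type one, so the 3,4-cis (4β) isomer accompanies 5. The product can also be alkylated again.
Fallback, setting out from 1 and 3 (through the benzylated diol F2 and the bromide F4 described above) and coming back at 5: neighbouring-group control.
- F2 is acetylated (Ac2O, pyridine, DMAP) to 3,4-di-O-acetyl-7,3',4',5'-tetra-O-benzylleucorobinetinidin F6.
- TMSOTf (CH2Cl2, −40 °C) ionises the 4-acetate. The 3-acetate closes onto C4 as a dioxolenium ion on the face of the C3 oxygen, so F4 can only enter anti. This gives 3-O-acetyl-7,3',4',5'-tetra-O-benzylrobinetinidol-(4α→6)-8-bromo-5,7,3',4',5'-penta-O-benzylepigallocatechin F7 as the single 3,4-trans isomer.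
- NaOMe in MeOH/THF removes the acetate to give the dimer F5, and the hydrogenolysis described above gives 5.

Step 1. NaBH4 is basic enough to deprotonate the 7-OH para to the ketone, and the resulting phenoxide makes the carbonyl a poor electrophile. The pyrogallol ring is also air-sensitive in this medium, so conversion or isolation of the water-soluble diol may be poor.
Fallback, setting out from 1 and coming back at 2: mask the phenols as silyl ethers.
- TBSCl and imidazole in DMF give 7,3',4',5'-tetra-O-(tert-butyldimethylsilyl)dihydrorobinetin F8.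
- NaBH4 in THF/MeOH at 0 °C then reduces an ordinary aryl ketone to the 3,4-trans diol 7,3',4',5'-tetra-O-(tert-butyldimethylsilyl)leucorobinetinidin F9.
- Et3N·3HF in THF at 0 °C removes the four silyl groups without base to give 2.

**Further compounds**
F1 | step 2 | 7,3',4',5'-tetra-O-benzyl-(2R,3R)-dihydrorobinetin | c1ccccc1COc1ccc2c(c1)O[C@H](c1cc(OCc3ccccc3)c(OCc3ccccc3)c(OCc3ccccc3)c1)[C@@H](O)C2=O
F2 | step 2 | 7,3',4',5'-tetra-O-benzyl-(2R,3S,4R)-leucorobinetinidin (2,3-trans-3,4-trans diol) | c1ccccc1COc1ccc2c(c1)O[C@H](c1cc(OCc3ccccc3)c(OCc3ccccc3)c(OCc3ccccc3)c1)[C@@H](O)[C@@H]2O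
F3 | step 2 | 5,7,3',4',5'-penta-O-benzyl-(2R,3R)-epigallocatechin | c1ccccc1COc1cc2c(c(OCc3ccccc3)c1)C[C@@H](O)[C@@H](c1cc(OCc3ccccc3)c(OCc3ccccc3)c(OCc3ccccc3)c1)O2
F4 | step 2 | 8-bromo-5,7,3',4',5'-penta-O-benzyl-(2R,3R)-epigallocatechin | c1ccccc1COc1c(Br)c2c(c(OCc3ccccc3)c1)C[C@@H](O)[C@@H](c1cc(OCc3ccccc3)c(OCc3ccccc3)c(OCc3ccccc3)c1)O2
F5 | step 2 | 7,3',4',5'-tetra-O-benzylrobinetinidol-(4α→6)-8-bromo-5,7,3',4',5'-penta-O-benzylepigallocatechin (2,3-trans-3,4-trans upper unit, 2,3-cis lower unit) | c1ccccc1COc1ccc2c(c1)O[C@H](c1cc(OCc3ccccc3)c(OCc3ccccc3)c(OCc3ccccc3)c1)[C@@H](O)[C@@H]2c1c(OCc3ccccc3)c(Br)c2c(c1OCc3ccccc3)C[C@@H](O)[C@@H](c1cc(OCc3ccccc3)c(OCc3ccccc3)c(OCc3ccccc3)c1)O2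
F6 | step 2 | 3,4-di-O-acetyl-7,3',4',5'-tetra-O-benzylleucorobinetinidin (2,3-trans-3,4-trans) | c1ccccc1COc1ccc2c(c1)O[C@H](c1cc(OCc3ccccc3)c(OCc3ccccc3)c(OCc3ccccc3)c1)[C@@H](OC(C)=O)[C@@H]2OC(C)=O
F7 | step 2 | 3-O-acetyl-7,3',4',5'-tetra-O-benzylrobinetinidol-(4α→6)-8-bromo-5,7,3',4',5'-penta-O-benzylepigallocatechin | c1ccccc1COc1ccc2c(c1)O[C@H](c1cc(OCc3ccccc3)c(OCc3ccccc3)c(OCc3ccccc3)c1)[C@@H](OC(C)=O)[C@@H]2c1c(OCc3ccccc3)c(Br)c2c(c1OCc3ccccc3)C[C@@H](O)[C@@H](c1cc(OCc3ccccc3)c(OCc3ccccc3)c(OCc3ccccc3)c1)O2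
F8 | step 1 | 7,3',4',5'-tetra-O-(tert-butyldimethylsilyl)-(2R,3R)-dihydrorobinetin | CC(C)(C)[Si](C)(C)Oc1ccc2c(c1)O[C@H](c1cc(O[Si](C)(C)C(C)(C)C)c(O[Si](C)(C)C(C)(C)C)c(O[Si](C)(C)C(C)(C)C)c1)[C@@H](O)C2=O
F9 | step 1 | 7,3',4',5'-tetra-O-(tert-butyldimethylsilyl)-(2R,3S,4R)-leucorobinetinidin (2,3-trans-3,4-trans diol) | CC(C)(C)[Si](C)(C)Oc1ccc2c(c1)O[C@H](c1cc(O[Si](C)(C)C(C)(C)C)c(O[Si](C)(C)C(C)(C)C)c(O[Si](C)(C)C(C)(C)C)c1)[C@@H](O)[C@@H]2O
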